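Locants used in the prose: lactone C1 (carbonyl), C2, C3, C4 (OCH2); arm C7 (carbinol), C8, C9 (CH2OH); DBF = the 2,3-dihydrobenzofuran with its own C2 and C3. Ring A sits on the C3 benzyl group and carries the arm, ring B is the benzo ring of the DBF, ring C is the guaiacyl ring on C7, ring D the guaiacyl ring on DBF C2. Systematic names use furan-2(3H)-one locants (furanone C3 = prose C2, furanone C4 = prose C3).

## Analysis of the target

The molecule is built on a trans-2,3-dibenzyl-γ-butyrolactone. The C3 benzyl ring (ring A) is a guaiacyl ring that carries, ortho to its phenol, an open 1,3-diol arm: C8 bears ring A and the C9 hydroxymethyl group, and C7 is a secondary benzylic carbinol on ring C. The C2 benzyl ring (ring B) is the benzo ring of a trans-2-aryl-3-hydroxymethyl-7-methoxy-DBF whose C2 carries ring D. There are six stereocentres in three pairs: lactone C2/C3 (S,S, trans), arm C7/C8 (S,S, hydroxyl and ring A anti in the extended chain) and DBF C2/C3 (R,S, trans); each pair is insulated from the others by a CH2–arene spacer, so none can control another and each needs its own source of absolute configuration. The arm on ring A and the furan ring on ring B are the same three-carbon unit in open and closed form: the DBF is what the arm becomes when the neighbouring phenol displaces the carbinol oxygen with inversion. Sensitive sites are the three free phenols, the p-hydroxybenzylic alcohol at C7 (ionisation, quinone methide formation, hydrogenolysis), the benzylic C2–O bond of the DBF (acid) and the lactone, whose C2 is epimerisable but already in the more stable trans arrangement. The hard centre is lactone C3, a lone CH stereocentre with three carbon substituents and no adjacent heteroatom to direct a reagent. The strategy rests on the position of C3 between C2 and the C4 OCH2 group: without the C2 benzyl group, the β-(arylmethyl)lactone is the oxygen-insertion product of a 3-(arylmethyl)cyclobutanone with a mirror plane through its carbonyl carbon and C3, so C3 can be set by choosing between two enantiotopic CH2 groups.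

## Retrosynthetic reasoning

**End game.** Target 34 comes from 33 by hydrogenolysis of three aryl benzyl ethers, and 33 from 32 by desilylation. Benzyl is used on all phenols because it survives every reagent of the route and leaves under neutral conditions that the C7 carbinol tolerates. The DBF hydroxymethyl group travels as a silyl ether because it must survive hydride, amide base and ruthenium.

**C9.** The C9 hydroxyl is traced back to a vinyl group (32 from 30 through aldehyde 31). Extending the arm by one alkene carbon turns it into a homoallylic alcohol, the product type of an allyl-metal addition to an aldehyde.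

**C7–C8.** This bond is cut next (30 from 28 and 15). It carries both arm stereocentres. Forming it by addition of an (E)-γ-aryl allylboronate to aldehyde 15 through a six-membered transition state gives the anti pair by geometry and the absolute sense from a chiral Brønsted acid. Cutting here, and not at the C8–ring A bond, lets ring A remain a plain aryl halide until late.

**Boronate.** Boronate 28 goes back to styrene 27 by cross-metathesis and 27 to aryl bromide 26 by a vinyl cross-coupling. The whole arm therefore hangs on one bromine atom that is inert until then.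

**Lactone C2.** The bond from C2 to the ring B methylene is cut (26 from 10 and 24). Enolate 25 of the monosubstituted lactone 10 is alkylated on the face away from the C3 substituent, so C3 sets C2. The route becomes convergent: ring B arrives with its finished DBF as benzylic bromide 24.

**Key disconnection.** Removing the ring oxygen of 10 gives cyclobutanone 8; the bond made forward is C4–O. Ketone 8 has no stereocentre and its two α-carbons are constitutionally identical, so the only task of the forward reaction is to tell two enantiotopic methylene groups apart in Criegee adduct 9. Cutting at C2–C3 or C3–CH2 instead would call for an auxiliary or a pre-formed stereocentre.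

**Cyclobutanone.** Ketone 8 comes from dichloroketone 7 by dechlorination, and 7 from allylarene 4 and ketene 6 (made from 5) by [2+2] cycloaddition. Arene 4 comes from 2 and 3, and 2 from 1, which supplies ring A with the allyl group in place.

**Ring B handles.** Bromide 24 is taken back through 23, 22 and 21 to 19 (via aldehyde 20). These are functional-group changes only: the C5 ester is the latent CH2Br and the C3 vinyl group the latent CH2OH.

**Furan ring.** The O1–C2 bond of the DBF is cut (19 from 18, 18 from 17). Closing it by displacement of the carbinol oxygen with inversion turns an anti homoallylic alcohol into the trans ring. The open precursor 17 therefore has the same stereochemical pattern as the ring A arm and calls for the same reaction.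

**Ring B arm.** Alcohol 17 comes from 14 and 15, and 14 through 13 and 12 from 11. Benzoate 11 supplies ring B with all four substituents placed, and the boronate sequence is rehearsed on a small molecule before it is needed on 26.

## Alternatives that were turned down

**Alternative 1:** Both carbinol-to-aryl-bearing-carbon bonds (arm C7–C8 and its counterpart that becomes DBF C2–C3) are cut at once. Forward, bis(allylboronate) lactone A2 adds twice to aldehyde 15 under a chiral phosphoric acid to give bis(homoallylic alcohol) A1. In its favour: it uses the hidden twofold relationship of the two side chains, sets four stereocentres in one flask, and the second addition turns residual enantiomeric error into a separable diastereomer. It is clearly shorter than the chosen route, which runs the same three operations twice. Against it: it says nothing about lactone C2 and C3, which need a separate asymmetric entry. It puts two sensitive allylboronates on the most advanced intermediate. Afterwards two equivalent benzylic carbinols must be treated differently, one closed with inversion onto the ring B phenol and one left alone. An activating reagent cannot distinguish them, so the ring A carbinol would be open to elimination or etherification. The chosen strategy gives up step count; in return each stereochemical event is isolated and checked on its own, the furan ring is closed on a small benzoate before the second carbinol exists, and lactone C3 is set by a catalyst.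

**Alternative 2:** The arm is cut at C8–C9 and C7–O. Forward, stilbene A4 takes up two molecules of formaldehyde A5 under a confined chiral imidodiphosphorimidate acid and closes to the trans 1,3-dioxane A3. In its favour: one step sets both arm centres and protects the diol, the stilbene comes from the same kind of aryl bromide lactone, and no boron reagent or ozonolysis is needed. On arm step count and atom economy it beats the chosen route (one step against four). Against it: the asymmetric reaction of this type is established for terminal styrenes, where the cation can form at only one carbon. A4 is an internal diaryl alkene with two electron-rich rings. Regiochemistry would rest on the small donor difference between the pivalate-bearing ring A and the benzyloxy ring C. A stepwise benzylic cation can lose the trans relationship. The methylene acetal must later be cleaved with strong acid, under which the C7 benzylic oxygen and the DBF ionise. The chosen route instead uses a closed chair transition state whose anti outcome follows from alkene geometry, and it delivers a free diol.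

**Alternative 3:** Ring B itself is cut at C3a–C7a and C4–C5. Forward, the alkyne tethered through oxygen in pyridazine A7 adds across the diazine and the two ring nitrogens are expelled, giving chloro-DBF A6 with the benzene and furan rings formed together. In its favour: regiochemistry is dictated by the tether, the methoxy and chloro positions are written into the heterocycle, and the tether stereocentres are not touched. For certainty of arene substitution it is at least as strong as buying the arene. Against it: it solves only the DBF fragment. The two stereocentres must still be made beforehand on the alkynyl alcohol, at a cost similar to one allylboration. The cycloaddition needs high temperature while a secondary benzylic ether on an electron-rich ring is present. The product carries an electron-rich aryl chloride that still needs several steps to become CH2Br. The chosen route buys ring B as benzoate 11, closes the furan ring at 0 °C and already has the one-carbon handle as an ester.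

Key step: step 5

Assumption: the (R) enantiomer of the H8-BINOL phosphoric acid and the (S) enantiomer of TRIP are taken as those that give the drawn configurations (migration leading to (S)-10; Si-face addition to aldehyde 15); if the sense of induction is opposite, the mirror-image acid is used and nothing else changes.

Shorthand in names: DBFm = {(2R,3S)-2-[4-(benzyloxy)-3-methoxyphenyl]-3-[(tert-butyldimethylsilyloxy)methyl]-7-methoxy-2,3-dihydrobenzofuran-5-yl}methyl. (S)-TRIP = (S)-3,3′-bis(2,4,6-triisopropylphenyl)-1,1′-binaphthyl-2,2′-diyl hydrogen phosphate.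

## Route

Step 1
Reactants: 1 eugenol
Product: 2 4-allyl-2-bromo-6-methoxyphenol
Conditions: NBS (1.0 equiv), i-Pr2NH (10 mol %), CH2Cl2, −40 → 0 °C, dark
Reagents that add atoms: N-bromosuccinimide, O=C1CCC(=O)N1Br
Why: Amine-mediated electrophilic aromatic bromination places bromine ortho to the free phenol, the only open position activated by it since para is blocked by the allyl group. The phenol ring is far more nucleophilic than the isolated terminal alkene at low temperature, so the double bond should be kept.

Step 2
Reactants: 2 4-allyl-2-bromo-6-methoxyphenol; 3 benzyl bromide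
Product: 4 5-allyl-2-(benzyloxy)-1-bromo-3-methoxybenzene
Conditions: K2CO3, DMF, rt
Reagents that add atoms: none
Why: Williamson etherification of the acidic 2,6-disubstituted phenol. Benzyl is chosen because it is inert to zinc, peroxide, amide base, palladium and ruthenium catalysis and leaves by neutral hydrogenolysis at the end.

Step 3
Reactants: 4 5-allyl-2-(benzyloxy)-1-bromo-3-methoxybenzene; 5 trichloroacetyl chloride
Product: 7 racemic 3-[4-(benzyloxy)-3-bromo-5-methoxybenzyl]-2,2-dichlorocyclobutan-1-one, via dichloroketene 6 (not isolated)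
Conditions: Zn–Cu couple, Et2O, ultrasound, 15–25 °C, slow addition of 5
Reagents that add atoms: none
Why: Thermal [2+2] cycloaddition of dichloroketene to an unactivated terminal alkene; the ketene carbonyl carbon bonds to the terminal CH2, so the arylmethyl group ends up at C3 next to CCl2. The C3 centre is racemic and irrelevant because it becomes prochiral again in step 4.

Step 4
Reactants: 7 racemic 3-[4-(benzyloxy)-3-bromo-5-methoxybenzyl]-2,2-dichlorocyclobutan-1-one
Product: 8 3-[4-(benzyloxy)-3-bromo-5-methoxybenzyl]cyclobutan-1-one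
Conditions: Zn dust, AcOH, rt → 60 °C
Reagents that add atoms: none
Why: Reductive dechlorination of an α,α-dichloroketone by zinc in acetic acid; the aryl bromide and the benzyl ether are inert here. The product has a mirror plane through the carbonyl carbon and C3.

Step 5
Reactants: 8 3-[4-(benzyloxy)-3-bromo-5-methoxybenzyl]cyclobutan-1-one
Product: 10 (S)-4-[4-(benzyloxy)-3-bromo-5-methoxybenzyl]dihydrofuran-2(3H)-one, via Criegee adduct 9 (not isolated)
Conditions: (R)-3,3′-di(pyren-1-yl)-H8-BINOL hydrogen phosphate (10 mol %), 30% aq. H2O2 (1.5 equiv), CHCl3, −40 °C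
Reagents that add atoms: hydrogen peroxide, OO
Why: The phosphoric acid activates the strained ketone, the peroxide adds to give Criegee adduct 9, and the adduct stays hydrogen-bonded to the bifunctional phosphate (P=O accepting, P–OH donating to the distal peroxide oxygen). One of the two α-CH2 groups, enantiotopic because of the mirror plane, then migrates from carbon to oxygen anti-periplanar to the breaking O–O bond while water leaves; this 1,2-shift forms the C4–O bond. The lactone ring is not closed from an open chain: it arises by enlargement of the four-membered ring by one oxygen atom, and relief of ring strain drives it. C3 becomes stereogenic only because the two methylene groups become different (CH2O against CH2C=O); none of its bonds is touched, and its S configuration is decided solely by which methylene the chiral pocket of the catalyst allows to migrate. The closest known reaction type is the chiral Brønsted acid-catalysed (and the enzymatic) Baeyer–Villiger desymmetrisation of 3-substituted cyclobutanones to β-substituted γ-butyrolactones. Only enantiotopic-group selection is needed: there is no regiochemical question because the α-carbons are constitutionally identical, and chemoselectivity comes from strain, the cyclobutanone reacting with H2O2 at −40 °C where the bromoarene and the ethers are inert. The enantiomeric purity of 10 is to be assayed by chiral HPLC before convergence and raised by recrystallisation if needed.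

Step 6
Reactants: 11 methyl 3-bromo-4-hydroxy-5-methoxybenzoate
Product: 12 methyl 3-bromo-5-methoxy-4-(triisopropylsilyloxy)benzoate
Conditions: TIPSOTf, 2,6-lutidine, CH2Cl2, 0 °C → rt
Reagents that add atoms: triisopropylsilyl trifluoromethanesulfonate, CC(C)[Si](OS(=O)(=O)C(F)(F)F)(C(C)C)C(C)C
Why: Silylation with the reactive triflate overcomes the flanking bromine and methoxy groups. The TIPS ether is orthogonal to the benzyl ether of the later ring D and is removed by fluoride just before ring closure.

Step 7
Reactants: 12 methyl 3-bromo-5-methoxy-4-(triisopropylsilyloxy)benzoate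
Product: 13 methyl 3-methoxy-4-(triisopropylsilyloxy)-5-vinylbenzoate
Conditions: vinylboronic acid pinacol ester (1.5 equiv), Pd(dppf)Cl2 (3 mol %), K2CO3, 1,4-dioxane/H2O (9:1), 80 °C
Reagents that add atoms: vinylboronic acid pinacol ester, C=CB1OC(C)(C)C(C)(C)O1
Why: Suzuki–Miyaura vinylation of the aryl bromide; the silyl ether, shielded by two ortho substituents, and the methyl ester should tolerate carbonate base at this temperature.

Step 8
Reactants: 13 methyl 3-methoxy-4-(triisopropylsilyloxy)-5-vinylbenzoate
Product: 14 methyl 3-methoxy-5-[(E)-3-(4,4,5,5-tetramethyl-1,3,2-dioxaborolan-2-yl)prop-1-en-1-yl]-4-(triisopropylsilyloxy)benzoate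
Conditions: allylboronic acid pinacol ester (3 equiv), second-generation Hoveyda–Grubbs catalyst RuCl2(H2IMes)(=CH-C6H4-2-O-i-Pr) (5 mol %), CH2Cl2, 40 °C
Reagents that add atoms: allylboronic acid pinacol ester, C=CCB1OC(C)(C)C(C)(C)O1
Why: Olefin cross-metathesis of the styrene with excess allylboronate, driven by loss of ethene. The styrenyl 1,2-disubstituted alkene forms under thermodynamic control as the E isomer, the geometry the anti addition of step 9 requires.

Step 9
Reactants: 14 methyl 3-methoxy-5-[(E)-3-(pinacolboryl)prop-1-en-1-yl]-4-(triisopropylsilyloxy)benzoate; 15 4-(benzyloxy)-3-methoxybenzaldehyde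
Product: 17 methyl 3-[(1S,2R)-1-(4-benzyloxy-3-methoxyphenyl)-1-hydroxybut-3-en-2-yl]-5-methoxy-4-(triisopropylsilyloxy)benzoate, via pinacol borate ester 16 (not isolated)
Conditions: (S)-TRIP (5 mol %), 4 Å MS, toluene, −30 → 0 °C; aq. NaHCO3 work-up
Reagents that add atoms: none
Why: Chiral phosphoric acid-catalysed allylboration through a closed chair transition state. The E-boronate places its aryl group equatorial and so gives the anti pair, while the acid, hydrogen-bonded to a boronate oxygen, selects the aldehyde face and sets C1 as S and C2 as R.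

Step 10
Reactants: 17 methyl 3-[(1S,2R)-1-(4-benzyloxy-3-methoxyphenyl)-1-hydroxybut-3-en-2-yl]-5-methoxy-4-(triisopropylsilyloxy)benzoate
Product: 18 methyl 3-[(1S,2R)-1-(4-benzyloxy-3-methoxyphenyl)-1-hydroxybut-3-en-2-yl]-4-hydroxy-5-methoxybenzoate
Conditions: TBAF (1.1 equiv), THF, 0 °C; aq. NH4Cl
Reagents that add atoms: none
Why: Fluoride cleaves the aryl silyl ether selectively; benzyl ether, ester, alkene and the secondary alcohol are untouched.

Step 11
Reactants: 18 methyl 3-[(1S,2R)-1-(4-benzyloxy-3-methoxyphenyl)-1-hydroxybut-3-en-2-yl]-4-hydroxy-5-methoxybenzoate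
Product: 19 methyl (2R,3R)-2-[4-(benzyloxy)-3-methoxyphenyl]-7-methoxy-3-vinyl-2,3-dihydrobenzofuran-5-carboxylate
Conditions: PPh3, DIAD, THF, 0 °C → rt
Reagents that add atoms: none
Why: Intramolecular Mitsunobu etherification (5-exo-tet): the acidic phenol para to the ester displaces the activated benzylic oxygen with inversion, which converts the anti open chain into the trans-2,3-disubstituted ring with C2 now R. Trans is also the thermodynamically preferred arrangement should the substitution take on ionic character.

Step 12
Reactants: 19 methyl (2R,3R)-2-[4-(benzyloxy)-3-methoxyphenyl]-7-methoxy-3-vinyl-2,3-dihydrobenzofuran-5-carboxylate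
Product: 21 methyl (2R,3S)-2-[4-(benzyloxy)-3-methoxyphenyl]-3-(hydroxymethyl)-7-methoxy-2,3-dihydrobenzofuran-5-carboxylate, via aldehyde 20 (not isolated)
Conditions: O3, CH2Cl2/MeOH (3:1), Sudan Red 7B, −78 °C; then NaBH4, −78 → 0 °C
Reagents that add atoms: ozone, [O-][O+]=O
Why: Ozonolysis of the only alkene with borohydride reduction in the same flask turns the vinyl group into CH2OH without isolating aldehyde 20, which could epimerise or open the furan ring by β-elimination. The aryl ester is not reduced by NaBH4 at 0 °C, and the change of descriptor at C3 is a priority change only.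

Step 13
Reactants: 21 methyl (2R,3S)-2-[4-(benzyloxy)-3-methoxyphenyl]-3-(hydroxymethyl)-7-methoxy-2,3-dihydrobenzofuran-5-carboxylate
Product: 22 methyl (2R,3S)-2-[4-(benzyloxy)-3-methoxyphenyl]-3-[(tert-butyldimethylsilyloxy)methyl]-7-methoxy-2,3-dihydrobenzofuran-5-carboxylate
Conditions: TBSCl, imidazole, DMF, rt
Reagents that add atoms: tert-butyldimethylsilyl chloride, CC(C)(C)[Si](C)(C)Cl
Why: Standard silylation of the primary alcohol; the TBS ether survives hydride, bromination, amide base, cross-coupling and metathesis and leaves with fluoride.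

Step 14
Reactants: 22 methyl (2R,3S)-2-[4-(benzyloxy)-3-methoxyphenyl]-3-[(tert-butyldimethylsilyloxy)methyl]-7-methoxy-2,3-dihydrobenzofuran-5-carboxylate
Product: 23 {(2R,3S)-2-[4-(benzyloxy)-3-methoxyphenyl]-3-[(tert-butyldimethylsilyloxy)methyl]-7-methoxy-2,3-dihydrobenzofuran-5-yl}methanol
Conditions: i-Bu2AlH (2.5 equiv), CH2Cl2, −78 → 0 °C; aq. potassium sodium tartrate
Reagents that add atoms: none
Why: Hydride reduction of the methyl ester to the benzylic alcohol, the handle for the bond to the lactone; no other group is reducible.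

Step 15
Reactants: 23 {(2R,3S)-2-[4-(benzyloxy)-3-methoxyphenyl]-3-[(tert-butyldimethylsilyloxy)methyl]-7-methoxy-2,3-dihydrobenzofuran-5-yl}methanol
Product: 24 (2R,3S)-2-[4-(benzyloxy)-3-methoxyphenyl]-5-(bromomethyl)-3-[(tert-butyldimethylsilyloxy)methyl]-7-methoxy-2,3-dihydrobenzofuran
Conditions: CBr4, PPh3, CH2Cl2, 0 °C; used at once
Reagents that add atoms: carbon tetrabromide, BrC(Br)(Br)Br
Why: Appel bromination under neutral conditions converts the electron-rich benzylic alcohol to the bromide without touching the silyl ether or the acid-sensitive benzylic ring ether.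

Step 16
Reactants: 10 (S)-4-[4-(benzyloxy)-3-bromo-5-methoxybenzyl]dihydrofuran-2(3H)-one; 24 (2R,3S)-2-[4-(benzyloxy)-3-methoxyphenyl]-5-(bromomethyl)-3-[(tert-butyldimethylsilyloxy)methyl]-7-methoxy-2,3-dihydrobenzofuran
Product: 26 (3S,4S)-4-[4-(benzyloxy)-3-bromo-5-methoxybenzyl]-3-(DBFm)dihydrofuran-2(3H)-one, via lithium enolate 25 (not isolated)
Conditions: LiN(SiMe3)2 (1.05 equiv), THF, −78 °C; then 24, DMPU, −78 → −40 °C
Reagents that add atoms: none
Why: Alkylation of the lactone enolate: the benzylic bromide approaches the face opposite to the arylmethyl group on the neighbouring carbon, giving the trans-disubstituted lactone and setting prose C2 as S. This is the standard diastereocontrol of dibenzylbutyrolactone synthesis, and trans is also the stable isomer, so later basic steps cannot erode it.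

Step 17
Reactants: 26 (3S,4S)-4-[4-(benzyloxy)-3-bromo-5-methoxybenzyl]-3-(DBFm)dihydrofuran-2(3H)-one
Product: 27 (3S,4S)-4-[4-(benzyloxy)-3-methoxy-5-vinylbenzyl]-3-(DBFm)dihydrofuran-2(3H)-one
Conditions: vinylboronic acid pinacol ester (1.5 equiv), Pd(dppf)Cl2 (5 mol %), K2CO3, 1,4-dioxane/H2O (9:1), 80 °C; work-up at pH 4
Reagents that add atoms: vinylboronic acid pinacol ester, C=CB1OC(C)(C)C(C)(C)O1
Why: Suzuki–Miyaura vinylation of the ring A bromide as in step 7. Any lactone opened by the base re-closes on mildly acidic work-up, and no stereocentre is at risk because C3 is not acidic and C2 is already trans.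

Step 18
Reactants: 27 (3S,4S)-4-[4-(benzyloxy)-3-methoxy-5-vinylbenzyl]-3-(DBFm)dihydrofuran-2(3H)-one
Product: 28 (3S,4S)-4-{4-(benzyloxy)-3-methoxy-5-[(E)-3-(4,4,5,5-tetramethyl-1,3,2-dioxaborolan-2-yl)prop-1-en-1-yl]benzyl}-3-(DBFm)dihydrofuran-2(3H)-one
Conditions: allylboronic acid pinacol ester (3 equiv), second-generation Hoveyda–Grubbs catalyst RuCl2(H2IMes)(=CH-C6H4-2-O-i-Pr) (5–10 mol %), CH2Cl2, 40 °C
Reagents that add atoms: allylboronic acid pinacol ester, C=CCB1OC(C)(C)C(C)(C)O1
Why: Cross-metathesis as in step 8; the styrene is the only alkene in 27, the conditions are neutral, and the E boronate is the thermodynamic product.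

Step 19
Reactants: 28 (3S,4S)-4-{4-(benzyloxy)-3-methoxy-5-[(E)-3-(pinacolboryl)prop-1-en-1-yl]benzyl}-3-(DBFm)dihydrofuran-2(3H)-one; 15 4-(benzyloxy)-3-methoxybenzaldehyde
Product: 30 (3S,4S)-4-{4-(benzyloxy)-3-[(1S,2R)-1-(4-benzyloxy-3-methoxyphenyl)-1-hydroxybut-3-en-2-yl]-5-methoxybenzyl}-3-(DBFm)dihydrofuran-2(3H)-one, via pinacol borate ester 29 (not isolated)
Conditions: (S)-TRIP (10 mol %), 4 Å MS, toluene, −30 → 0 °C; aq. NaHCO3 work-up
Reagents that add atoms: none
Why: The same chiral phosphoric acid-catalysed allylboration as in step 9, with the same acid enantiomer: the chair transition state with the E-boronate gives the anti pair and the acid selects the aldehyde face, setting C7 as S and C8. The four existing stereocentres are separated from the reacting atoms by an arene and a methylene group and cannot bias the addition, so control is by catalyst alone.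

Step 20
Reactants: 30 (3S,4S)-4-{4-(benzyloxy)-3-[(1S,2R)-1-(4-benzyloxy-3-methoxyphenyl)-1-hydroxybut-3-en-2-yl]-5-methoxybenzyl}-3-(DBFm)dihydrofuran-2(3H)-one
Product: 32 (3S,4S)-4-{4-(benzyloxy)-3-[(1S,2S)-1-(4-benzyloxy-3-methoxyphenyl)-1,3-dihydroxypropan-2-yl]-5-methoxybenzyl}-3-(DBFm)dihydrofuran-2(3H)-one, via aldehyde 31 (not isolated)
Conditions: O3, CH2Cl2/MeOH (3:1), Sudan Red 7B, −78 °C; then NaBH4, −78 → 0 °C
Reagents that add atoms: ozone, [O-][O+]=O
Why: Ozonolysis with the indicator dye stops at the terminal alkene, and immediate borohydride reduction converts the β-hydroxy aldehyde 31 into the diol before retro-aldol cleavage or epimerisation at C8. The lactone is not reduced by NaBH4 at this temperature, and the change of descriptor at C8 is a priority change only.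

Step 21
Reactants: 32 (3S,4S)-4-{4-(benzyloxy)-3-[(1S,2S)-1-(4-benzyloxy-3-methoxyphenyl)-1,3-dihydroxypropan-2-yl]-5-methoxybenzyl}-3-(DBFm)dihydrofuran-2(3H)-one
Product: 33 (3S,4S)-3-({(2R,3S)-2-[4-(benzyloxy)-3-methoxyphenyl]-3-(hydroxymethyl)-7-methoxy-2,3-dihydrobenzofuran-5-yl}methyl)-4-{4-(benzyloxy)-3-[(1S,2S)-1-(4-benzyloxy-3-methoxyphenyl)-1,3-dihydroxypropan-2-yl]-5-methoxybenzyl}dihydrofuran-2(3H)-one
Conditions: TBAF, AcOH (1:1), THF, rt
Reagents that add atoms: none
Why: Buffered fluoride removes the primary TBS ether without acid (which would ionise the C7 carbinol) and without free base at the lactone.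

Step 22
Reactants: 33 (3S,4S)-3-({(2R,3S)-2-[4-(benzyloxy)-3-methoxyphenyl]-3-(hydroxymethyl)-7-methoxy-2,3-dihydrobenzofuran-5-yl}methyl)-4-{4-(benzyloxy)-3-[(1S,2S)-1-(4-benzyloxy-3-methoxyphenyl)-1,3-dihydroxypropan-2-yl]-5-methoxybenzyl}dihydrofuran-2(3H)-one
Product: 34 (3S,4S)-3-{[(2R,3S)-2-(4-hydroxy-3-methoxyphenyl)-3-(hydroxymethyl)-7-methoxy-2,3-dihydrobenzofuran-5-yl]methyl}-4-{3-[(1S,2S)-1,3-dihydroxy-1-(4-hydroxy-3-methoxyphenyl)propan-2-yl]-4-hydroxy-5-methoxybenzyl}dihydrofuran-2(3H)-one (target)
Conditions: H2 (1 atm), 10% Pd/C, EtOAc/EtOH (1:1), rt, stopped at the end-point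
Reagents that add atoms: none
Why: Hydrogenolysis of three aryl benzyl ethers, which cleave much faster than the C7 benzylic C–OH bond or the benzylic C–O bond of the furan ring under neutral conditions at atmospheric pressure. No stereocentre is involved.

## Compound list

1 | eugenol (4-allyl-2-methoxyphenol) | C=CCc1ccc(O)c(OC)c1 | starting material
2 | 4-allyl-2-bromo-6-methoxyphenol | C=CCc1cc(Br)c(O)c(OC)c1 | intermediate
3 | benzyl bromide | BrCc1ccccc1 | starting material
4 | 5-allyl-2-(benzyloxy)-1-bromo-3-methoxybenzene | C=CCc1cc(Br)c(OCc2ccccc2)c(OC)c1 | intermediate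
5 | trichloroacetyl chloride | O=C(Cl)C(Cl)(Cl)Cl | starting material
6 | dichloroketene | O=C=C(Cl)Cl | intermediate
7 | racemic 3-[4-(benzyloxy)-3-bromo-5-methoxybenzyl]-2,2-dichlorocyclobutan-1-one | O=C1CC(Cc2cc(Br)c(OCc3ccccc3)c(OC)c2)C1(Cl)Cl | intermediate
8 | 3-[4-(benzyloxy)-3-bromo-5-methoxybenzyl]cyclobutan-1-one | O=C1CC(Cc2cc(Br)c(OCc3ccccc3)c(OC)c2)C1 | intermediate
9 | Criegee adduct, 3-[4-(benzyloxy)-3-bromo-5-methoxybenzyl]-1-hydroperoxycyclobutan-1-ol | OOC1(O)CC(Cc2cc(Br)c(OCc3ccccc3)c(OC)c2)C1 | intermediate
10 | (S)-4-[4-(benzyloxy)-3-bromo-5-methoxybenzyl]dihydrofuran-2(3H)-one | COc1cc(C[C@@H]2COC(=O)C2)cc(Br)c1OCc1ccccc1 | intermediate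
11 | methyl 3-bromo-4-hydroxy-5-methoxybenzoate | COC(=O)c1cc(Br)c(O)c(OC)c1 | starting material
12 | methyl 3-bromo-5-methoxy-4-(triisopropylsilyloxy)benzoate | COC(=O)c1cc(Br)c(O[Si](C(C)C)(C(C)C)C(C)C)c(OC)c1 | intermediate
13 | methyl 3-methoxy-4-(triisopropylsilyloxy)-5-vinylbenzoate | COC(=O)c1cc(C=C)c(O[Si](C(C)C)(C(C)C)C(C)C)c(OC)c1 | intermediate
14 | methyl 3-methoxy-5-[(E)-3-(pinacolboryl)prop-1-en-1-yl]-4-(triisopropylsilyloxy)benzoate | COC(=O)c1cc(/C=C/CB2OC(C)(C)C(C)(C)O2)c(O[Si](C(C)C)(C(C)C)C(C)C)c(OC)c1 | intermediate
15 | 4-(benzyloxy)-3-methoxybenzaldehyde | COc1cc(C=O)ccc1OCc1ccccc1 | starting material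
16 | pinacol borate ester of 17 (O–B bond at the (1S) carbinol oxygen, (2R) unchanged) | COC(=O)c1cc(OC)c(O[Si](C(C)C)(C(C)C)C(C)C)c(c1)[C@@H](C=C)[C@H](OB1OC(C)(C)C(C)(C)O1)c1ccc(OCc2ccccc2)c(OC)c1 | intermediate
17 | methyl 3-[(1S,2R)-1-(4-benzyloxy-3-methoxyphenyl)-1-hydroxybut-3-en-2-yl]-5-methoxy-4-(triisopropylsilyloxy)benzoate | COC(=O)c1cc(OC)c(O[Si](C(C)C)(C(C)C)C(C)C)c(c1)[C@@H](C=C)[C@H](O)c1ccc(OCc2ccccc2)c(OC)c1 | intermediate
18 | methyl 3-[(1S,2R)-1-(4-benzyloxy-3-methoxyphenyl)-1-hydroxybut-3-en-2-yl]-4-hydroxy-5-methoxybenzoate | COC(=O)c1cc(OC)c(O)c(c1)[C@@H](C=C)[C@H](O)c1ccc(OCc2ccccc2)c(OC)c1 | intermediate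
19 | methyl (2R,3R)-2-[4-(benzyloxy)-3-methoxyphenyl]-7-methoxy-3-vinyl-2,3-dihydrobenzofuran-5-carboxylate (trans) | COC(=O)c1cc(OC)c2c(c1)[C@@H](C=C)[C@H](c1ccc(OCc3ccccc3)c(OC)c1)O2 | intermediate
20 | methyl (2R,3R)-2-[4-(benzyloxy)-3-methoxyphenyl]-3-formyl-7-methoxy-2,3-dihydrobenzofuran-5-carboxylate (trans) | COC(=O)c1cc(OC)c2c(c1)[C@@H](C=O)[C@H](c1ccc(OCc3ccccc3)c(OC)c1)O2 | intermediate
21 | methyl (2R,3S)-2-[4-(benzyloxy)-3-methoxyphenyl]-3-(hydroxymethyl)-7-methoxy-2,3-dihydrobenzofuran-5-carboxylate | COC(=O)c1cc(OC)c2c(c1)[C@@H](CO)[C@H](c1ccc(OCc3ccccc3)c(OC)c1)O2 | intermediate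
22 | methyl (2R,3S)-2-[4-(benzyloxy)-3-methoxyphenyl]-3-[(tert-butyldimethylsilyloxy)methyl]-7-methoxy-2,3-dihydrobenzofuran-5-carboxylate | COC(=O)c1cc(OC)c2c(c1)[C@@H](CO[Si](C)(C)C(C)(C)C)[C@H](c1ccc(OCc3ccccc3)c(OC)c1)O2 | intermediate
23 | {(2R,3S)-2-[4-(benzyloxy)-3-methoxyphenyl]-3-[(tert-butyldimethylsilyloxy)methyl]-7-methoxy-2,3-dihydrobenzofuran-5-yl}methanol | OCc1cc(OC)c2c(c1)[C@@H](CO[Si](C)(C)C(C)(C)C)[C@H](c1ccc(OCc3ccccc3)c(OC)c1)O2 | intermediate
24 | (2R,3S)-2-[4-(benzyloxy)-3-methoxyphenyl]-5-(bromomethyl)-3-[(tert-butyldimethylsilyloxy)methyl]-7-methoxy-2,3-dihydrobenzofuran | BrCc1cc(OC)c2c(c1)[C@@H](CO[Si](C)(C)C(C)(C)C)[C@H](c1ccc(OCc3ccccc3)c(OC)c1)O2 | intermediate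
25 | lithium enolate of 10 (lithium (S)-3-[4-(benzyloxy)-3-bromo-5-methoxybenzyl]-2,3-dihydrofuran-5-olate) | [Li+].COc1cc(C[C@@H]2COC([O-])=C2)cc(Br)c1OCc1ccccc1 | intermediate
26 | (3S,4S)-4-[4-(benzyloxy)-3-bromo-5-methoxybenzyl]-3-(DBFm)dihydrofuran-2(3H)-one | COc1cc(C[C@@H]2COC(=O)[C@H]2Cc2cc(OC)c3c(c2)[C@@H](CO[Si](C)(C)C(C)(C)C)[C@H](c2ccc(OCc4ccccc4)c(OC)c2)O3)cc(Br)c1OCc1ccccc1 | intermediate
27 | (3S,4S)-4-[4-(benzyloxy)-3-methoxy-5-vinylbenzyl]-3-(DBFm)dihydrofuran-2(3H)-one | COc1cc(C[C@@H]2COC(=O)[C@H]2Cc2cc(OC)c3c(c2)[C@@H](CO[Si](C)(C)C(C)(C)C)[C@H](c2ccc(OCc4ccccc4)c(OC)c2)O3)cc(C=C)c1OCc1ccccc1 | intermediate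
28 | (3S,4S)-4-{4-(benzyloxy)-3-methoxy-5-[(E)-3-(pinacolboryl)prop-1-en-1-yl]benzyl}-3-(DBFm)dihydrofuran-2(3H)-one | COc1cc(C[C@@H]2COC(=O)[C@H]2Cc2cc(OC)c3c(c2)[C@@H](CO[Si](C)(C)C(C)(C)C)[C@H](c2ccc(OCc4ccccc4)c(OC)c2)O3)cc(/C=C/CB2OC(C)(C)C(C)(C)O2)c1OCc1ccccc1 | intermediate
29 | pinacol borate ester of 30 (O–B bond at the C7 oxygen) | COc1cc([C@@H](OB6OC(C)(C)C(C)(C)O6)[C@H](C=C)c2cc(C[C@@H]3COC(=O)[C@H]3Cc3cc(OC)c4c(c3)[C@@H](CO[Si](C)(C)C(C)(C)C)[C@H](c3ccc(OCc5ccccc5)c(OC)c3)O4)cc(OC)c2OCc2ccccc2)ccc1OCc1ccccc1 | intermediate
30 | (3S,4S)-4-{4-(benzyloxy)-3-[(1S,2R)-1-(4-benzyloxy-3-methoxyphenyl)-1-hydroxybut-3-en-2-yl]-5-methoxybenzyl}-3-(DBFm)dihydrofuran-2(3H)-one | COc1cc([C@@H](O)[C@H](C=C)c2cc(C[C@@H]3COC(=O)[C@H]3Cc3cc(OC)c4c(c3)[C@@H](CO[Si](C)(C)C(C)(C)C)[C@H](c3ccc(OCc5ccccc5)c(OC)c3)O4)cc(OC)c2OCc2ccccc2)ccc1OCc1ccccc1 | intermediate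
31 | (3S,4S)-4-{4-(benzyloxy)-3-[(1S,2R)-1-(4-benzyloxy-3-methoxyphenyl)-1-hydroxy-3-oxopropan-2-yl]-5-methoxybenzyl}-3-(DBFm)dihydrofuran-2(3H)-one | COc1cc([C@@H](O)[C@H](C=O)c2cc(C[C@@H]3COC(=O)[C@H]3Cc3cc(OC)c4c(c3)[C@@H](CO[Si](C)(C)C(C)(C)C)[C@H](c3ccc(OCc5ccccc5)c(OC)c3)O4)cc(OC)c2OCc2ccccc2)ccc1OCc1ccccc1 | intermediate
32 | (3S,4S)-4-{4-(benzyloxy)-3-[(1S,2S)-1-(4-benzyloxy-3-methoxyphenyl)-1,3-dihydroxypropan-2-yl]-5-methoxybenzyl}-3-(DBFm)dihydrofuran-2(3H)-one | COc1cc([C@@H](O)[C@H](CO)c2cc(C[C@@H]3COC(=O)[C@H]3Cc3cc(OC)c4c(c3)[C@@H](CO[Si](C)(C)C(C)(C)C)[C@H](c3ccc(OCc5ccccc5)c(OC)c3)O4)cc(OC)c2OCc2ccccc2)ccc1OCc1ccccc1 | intermediate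
33 | tri-O-benzyl ether of the target (benzyl on the phenols of rings A, C and D; all alcohols free; configurations as in 34) | COc1cc([C@@H](O)[C@H](CO)c2cc(C[C@@H]3COC(=O)[C@H]3Cc3cc(OC)c4c(c3)[C@@H](CO)[C@H](c3ccc(OCc5ccccc5)c(OC)c3)O4)cc(OC)c2OCc2ccccc2)ccc1OCc1ccccc1 | intermediate
34 | (3S,4S)-3-{[(2R,3S)-2-(4-hydroxy-3-methoxyphenyl)-3-(hydroxymethyl)-7-methoxy-2,3-dihydrobenzofuran-5-yl]methyl}-4-{3-[(1S,2S)-1,3-dihydroxy-1-(4-hydroxy-3-methoxyphenyl)propan-2-yl]-4-hydroxy-5-methoxybenzyl}dihydrofuran-2(3H)-one | COc1cc([C@@H](O)[C@H](CO)c2cc(C[C@@H]3COC(=O)[C@H]3Cc3cc(OC)c4c(c3)[C@@H](CO)[C@H](c3ccc(O)c(OC)c3)O4)cc(OC)c2O)ccc1O | target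

## Step count and least certain steps

Total: 22 steps. Longest linear sequence: 17 steps (from 11 through steps 6–15, then steps 16–22). The eugenol branch contributes 5 steps (1–5) before the convergence in step 16.

**Step 5 (key step).** The likely failure is incomplete discrimination between the two enantiotopic methylene groups during migration, because the only group that tells them apart, the aryl ring, sits one carbon away from the four-membered ring and offers the catalyst little to hold.
Fallback, from 8 back to 10: desymmetrise the ketone by enantioselective deprotonation instead of oxygen insertion. Ketone 8 is treated with the appropriate enantiomer of LiN[CH(CH3)Ph]2 in THF at −100 °C with Et3SiCl present, giving (S)-{[3-(4-benzyloxy-3-bromo-5-methoxybenzyl)cyclobut-1-en-1-yl]oxy}triethylsilane F1. Ozonolysis of the enol ether double bond with NaBH4 work-up gives (S)-3-(4-benzyloxy-3-bromo-5-methoxybenzyl)-4-hydroxybutanoic acid F2, which closes to lactone 10 on acidification.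

**Step 19 (and step 9, the same reaction on the small fragment).** The likely failure is loss of facial selectivity through an uncatalysed background addition, which is anti-selective but blind to the aldehyde face. The ortho-benzyloxy γ-aryl boronate is hindered and aldehyde 15 is electron-rich, so the catalysed pathway is slowed. In step 19 the error would appear as a diastereomer of a large molecule.
Fallback, from 26 back to 30: replace the boronate by a catalytic allyl-ruthenium route. Sonogashira coupling of 26 with propyne (Pd(PPh3)2Cl2, CuI, Et3N) gives the 1-aryl-1-propyne F3, that is 26 with prop-1-ynyl in place of bromine. F3 is coupled with (4-benzyloxy-3-methoxyphenyl)methanol F4 under RuH2(CO)(PPh3)3 with a Josiphos-type ligand in THF at 95 °C. Alcohol dehydrogenation, alkyne-to-allene isomerisation and hydrometalation give a chiral allyl-ruthenium species that adds to the aldehyde formed in situ, which is the anti-selective, enantioselective carbonyl (α-aryl)allylation, and this returns 30.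

**Step 18 (and step 8).** The likely failure is stalling of the metathesis: the ruthenium benzylidene formed from the styrene can chelate to the ortho-benzyloxy oxygen, while self-metathesis of the allylboronate consumes the partner. Partial Z-alkene formation would leak into the syn arm in step 19.
Fallback, from 26 back to 28: Suzuki–Miyaura coupling of 26 with (E)-3-(4,4,5,5-tetramethyl-1,3,2-dioxaborolan-2-yl)prop-2-en-1-ol F5 gives the (E)-cinnamyl alcohol F6 with fixed geometry. Palladium-catalysed borylation of the allylic alcohol with B2pin2 ([Pd(MeCN)4](BF4)2, DMSO/MeOH, 50 °C) through a π-allyl intermediate gives the linear E boronate 28. The same two operations would serve from 12 to 14.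

**Step 20 (and step 12).** The likely failures are over-oxidation of the four electron-rich arenes by ozone once the alkene is consumed, and retro-aldol cleavage or epimerisation at C8 at the aldehyde stage, because the aldehyde is β-hydroxylated and α-arylated.
Fallback, from 30 back to 32: dihydroxylation of the vinyl group (K2OsO2(OH)4 catalytic, NMO, acetone/H2O) gives the triol F7. Cleavage with NaIO4 at pH 7 and reduction with NaBH4 at −20 °C then give 32, again through aldehyde 31 but without any oxidant that attacks arenes.

**Step 11.** The likely failure is ionisation of the activated, electron-rich benzylic alcohol before the phenoxide attacks. That opens elimination toward the conjugated diene (C8–H is benzylic and allylic) and removes the guarantee of inversion.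
Fallback, from 18 back to 19: give up stereospecific displacement and close the ring under thermodynamic control. Catalytic TsOH in CH2Cl2 at rt takes 18 through the p-alkoxybenzyl cation, which the neighbouring phenol traps to the more stable trans ring; C3 is not involved and keeps its configuration. No new compound is made.

## Further compounds

F1 | step 5 | (S)-{[3-(4-benzyloxy-3-bromo-5-methoxybenzyl)cyclobut-1-en-1-yl]oxy}triethylsilane | CC[Si](CC)(CC)OC1=C[C@@H](Cc2cc(Br)c(OCc3ccccc3)c(OC)c2)C1
F2 | step 5 | (S)-3-(4-benzyloxy-3-bromo-5-methoxybenzyl)-4-hydroxybutanoic acid | OC[C@@H](Cc1cc(Br)c(OCc2ccccc2)c(OC)c1)CC(=O)O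
F3 | step 19 | (3S,4S)-4-[4-(benzyloxy)-3-methoxy-5-(prop-1-yn-1-yl)benzyl]-3-(DBFm)dihydrofuran-2(3H)-one | COc1cc(C[C@@H]2COC(=O)[C@H]2Cc2cc(OC)c3c(c2)[C@@H](CO[Si](C)(C)C(C)(C)C)[C@H](c2ccc(OCc4ccccc4)c(OC)c2)O3)cc(C#CC)c1OCc1ccccc1
F4 | step 19 | (4-benzyloxy-3-methoxyphenyl)methanol | COc1cc(CO)ccc1OCc1ccccc1
F5 | step 18 | (E)-3-(4,4,5,5-tetramethyl-1,3,2-dioxaborolan-2-yl)prop-2-en-1-ol | OC/C=C/B1OC(C)(C)C(C)(C)O1
F6 | step 18 | (3S,4S)-4-{4-(benzyloxy)-3-[(E)-3-hydroxyprop-1-en-1-yl]-5-methoxybenzyl}-3-(DBFm)dihydrofuran-2(3H)-one | COc1cc(C[C@@H]2COC(=O)[C@H]2Cc2cc(OC)c3c(c2)[C@@H](CO[Si](C)(C)C(C)(C)C)[C@H](c2ccc(OCc4ccccc4)c(OC)c2)O3)cc(/C=C/CO)c1OCc1ccccc1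
F7 | step 20 | triol from dihydroxylation of the vinyl group of 30 (new secondary carbinol as an epimer mixture) | COc1cc([C@@H](O)[C@H](C(O)CO)c2cc(C[C@@H]3COC(=O)[C@H]3Cc3cc(OC)c4c(c3)[C@@H](CO[Si](C)(C)C(C)(C)C)[C@H](c3ccc(OCc5ccccc5)c(OC)c3)O4)cc(OC)c2OCc2ccccc2)ccc1OCc1ccccc1
F0 | step 11 | none | none
A1 | alternative 1 | lactone bis(anti homoallylic alcohol) carrying both arms with vinyl as latent CH2OH | COc1cc([C@@H](O)[C@H](C=C)c2cc(C[C@@H]3COC(=O)[C@H]3Cc3cc(OC)c(O[Si](C(C)C)(C(C)C)C(C)C)c(c3)[C@@H](C=C)[C@H](O)c3ccc(OCc4ccccc4)c(OC)c3)cc(OC)c2OCc2ccccc2)ccc1OCc1ccccc1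
A2 | alternative 1 | (3S,4S)-lactone with an (E)-3-(pinacolboryl)prop-1-enyl group on ring A (benzyl ether) and on ring B (TIPS ether) | COc1cc(C[C@@H]2COC(=O)[C@H]2Cc2cc(OC)c(O[Si](C(C)C)(C(C)C)C(C)C)c(/C=C/CB3OC(C)(C)C(C)(C)O3)c2)cc(/C=C/CB2OC(C)(C)C(C)(C)O2)c1OCc1ccccc1
A3 | alternative 2 | lactone bearing the trans-4-(4-benzyloxy-3-methoxyphenyl)-1,3-dioxan-5-yl group on ring A (pivalate on the ring A phenol) | COc1cc(C[C@@H]2COC(=O)C2)cc([C@H]2COCO[C@@H]2c2ccc(OCc3ccccc3)c(OC)c2)c1OC(=O)C(C)(C)C
A4 | alternative 2 | (E)-stilbene joining ring A of the (S)-lactone (pivalate) to the 4-benzyloxy-3-methoxyphenyl ring | COc1cc(C[C@@H]2COC(=O)C2)cc(/C=C/c2ccc(OCc3ccccc3)c(OC)c2)c1OC(=O)C(C)(C)C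
A5 | alternative 2 | formaldehyde | C=O
A6 | alternative 3 | trans-2-(4-benzyloxy-3-methoxyphenyl)-3-(tert-butyldimethylsilyloxymethyl)-5-chloro-7-methoxy-2,3-dihydrobenzofuran | Clc1cc(OC)c2c(c1)[C@@H](CO[Si](C)(C)C(C)(C)C)[C@H](c1ccc(OCc3ccccc3)c(OC)c1)O2
A7 | alternative 3 | 6-chloro-4-methoxypyridazin-3-yl ether of the anti 1-(4-benzyloxy-3-methoxyphenyl)-2-(tert-butyldimethylsilyloxymethyl)but-3-yn-1-ol | COc1cc(Cl)nnc1O[C@@H](c1ccc(OCc2ccccc2)c(OC)c1)[C@H](CO[Si](C)(C)C(C)(C)C)C#C
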